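## Retrosynthetic overview
1. Last operation: one hydride/acid sequence turns both acyl groups into the two CH2OH groups. It also removes the auxiliary, acetate, silyl ether and acetal.
2. Cα–Cβ bond of the guaiacylglycerol unit: anti-selective glycolate aldol of an aryloxyacetyl oxazolidinone with vanillin acetate (erythro pair).
3. C2–C3 bond of the dihydrobenzofuran: enantioselective Rh-carbene insertion into the ArCH2–O C–H bond. It is run in one pot with acetalisation of the free aldehyde, so two rings close in one operation.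
4. The diazo ester comes from an aryl iodide and ethyl diazoacetate (Pd). The iodide comes from 5-iodovanillin and a syringyl alcohol ether (Mitsunobu).
5. Ring order: the three benzene rings are bought. The dihydrofuran and a temporary 1,3-dioxolane form together (step 6), and the dioxolane is opened again in step 8.

Assumption: the sense of induction in steps 6 and 7 is taken from the closest published substrates (cis-2-aryl-dihydrobenzofuran-3-carboxylates; chelated imide enolates).

Abbreviations:
- Xc = (R)-4-benzyl-2-oxo-1,3-oxazolidin-3-yl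
- Cα = ArCH–O, Cβ = CH–OAr, Cγ = CH2OH of the glycerol chain

## Route

Step 1
Reactants: 1 syringaldehyde
Product: 2 syringyl alcohol (4-(hydroxymethyl)-2,6-dimethoxyphenol)
Conditions: NaBH4, EtOH, 0 °C
Reagents that add atoms: none
Why: Borohydride reduction of an aryl aldehyde that leaves the phenol alone and creates no stereocentre.

Step 2
Reactants: 3 (R)-4-benzyl-1,3-oxazolidin-2-one; 4 bromoacetyl bromide
Product: 5 (R)-4-benzyl-3-(bromoacetyl)-1,3-oxazolidin-2-one
Conditions: n-BuLi, THF, −78 °C; then 4, −78→0 °C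
Reagents that add atoms: none
Why: Evans N-acylation, in which the acyl bromide reacts far faster than the alkyl bromide and the stereocentre is bought with 3.

Step 3
Reactants: 2 syringyl alcohol; 5 bromoacetyl imide
Product: 6 Xc-C(=O)CH2-O-aryl ether of 2 (3-{[4-(hydroxymethyl)-2,6-dimethoxyphenoxy]acetyl} imide)
Conditions: K2CO3, acetone, rt→40 °C
Reagents that add atoms: none
Why: Williamson ether synthesis, because K2CO3 deprotonates only the phenol and the α-bromo imide is a very good SN2 partner, so the benzylic OH stays free.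

Step 4
Reactants: 6 benzylic alcohol; 7 5-iodovanillin
Product: 8 3-iodo-5-methoxy-4-({3,5-dimethoxy-4-[2-oxo-2-Xc-ethoxy]benzyl}oxy)benzaldehyde
Conditions: PPh3, DIAD, THF, 0 °C→rt
Reagents that add atoms: none
Why: Mitsunobu etherification of a primary electron-rich benzylic alcohol with an acidic phenol (pKa about 7), under neutral conditions that spare aldehyde and imide.

Step 5
Reactants: 8 aryl iodide; 9 ethyl diazoacetate
Product: 10 ethyl 2-diazo-2-[5-formyl-3-methoxy-2-({3,5-dimethoxy-4-[2-oxo-2-Xc-ethoxy]benzyl}oxy)phenyl]acetate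
Conditions: Pd(PPh3)4 (5 mol%), Ag2CO3 (0.5 equiv), Et3N, PhMe, rt
Reagents that add atoms: none
Why: Pd-catalysed cross-coupling of an aryl iodide with ethyl diazoacetate with retention of the diazo group, which runs at room temperature and tolerates the aldehyde.

Step 6 (key step)
Reactants: 10 aryl diazoacetate
Product: 13 ethyl (2R,3R)-trans-5-(1,3-dioxolan-2-yl)-7-methoxy-2-{3,5-dimethoxy-4-[2-oxo-2-Xc-ethoxy]phenyl}-2,3-dihydrobenzofuran-3-carboxylate, via cis-dihydrobenzofuran aldehyde 11 (not isolated), via cis-dihydrobenzofuran dioxolane 12 (not isolated)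
Conditions: Rh2(S-PTTL)4 (1 mol%), PhMe, −60 °C; then (TMSOCH2)2, TMSOTf (5 mol%), CH2Cl2, −78→−20 °C; then DBU, rt→40 °C (one pot)
Reagents that add atoms: 1,2-bis(trimethylsiloxy)ethane C[Si](C)(C)OCCO[Si](C)(C)C
Why: Enantioselective intramolecular 1,5 C–H insertion of the donor/acceptor Rh carbene into the hydridic ArCH2–O bond closes the dihydrofuran as the cis-(2R,3S) ester (catalyst sets C2), aprotic Noyori acetalisation closes the dioxolane in the same flask, and the DBU quench epimerises only the acidic C3–H to the more stable trans-(2R,3R) ester.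

Step 7
Reactants: 13 glycolyl imide; 14 vanillin acetate (4-acetoxy-3-methoxybenzaldehyde)
Product: 15 O-TMS anti-aldol adduct: imide Xc-C(=O)-CβH(OAr)-CαH(OTMS)-(4-acetoxy-3-methoxyphenyl) with acyl descriptors (2S,3S)
Conditions: MgCl2 (20 mol%), Et3N (2 equiv), TMSCl (1.5 equiv), EtOAc, rt
Reagents that add atoms: chlorotrimethylsilane C[Si](C)(C)Cl
Why: Proposed new method: MgCl2/Et3N soft enolisation gives the Mg-chelated Z-enolate, whose face anti to the (R)-benzyl group adds to the aldehyde through a closed boat-like transition state while TMSCl traps the aldolate and releases Mg, which sets Cβ (2S in the imide, R in the target) and the anti (erythro) Cα (S); the closest known reaction type is the Evans MgCl2/TMSCl-catalysed anti-aldol of N-propionyloxazolidinones with aromatic aldehydes, extended here to an aryloxyacetyl imide, and the ethyl ester and acetal are inert to these conditions.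

Step 8
Reactants: 15 protected aldol adduct
Product: 17 target CID53356209, via reduced acetal silyl ether 16 (not isolated)
Conditions: LiBH4, MeOH (additive), THF, 0 °C→rt; then 1 M HCl, THF, rt
Reagents that add atoms: water O
Why: Reductive cleavage of the Evans imide together with ester and aryl acetate reduction by LiBH4 (the TMS ether blocks retro-aldol), followed by mild acid hydrolysis of the dioxolane and silyl ether, with no stereocentre touched.

## Compound list
1 | syringaldehyde | COc1cc(C=O)cc(OC)c1O | starting material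
2 | syringyl alcohol | COc1cc(CO)cc(OC)c1O | intermediate
3 | (R)-4-benzyl-1,3-oxazolidin-2-one | O=C1N[C@H](Cc2ccccc2)CO1 | starting material
4 | bromoacetyl bromide | BrCC(Br)=O | starting material
5 | (R)-4-benzyl-3-(bromoacetyl)-1,3-oxazolidin-2-one | O=C(CBr)N1[C@H](Cc2ccccc2)COC1=O | intermediate
6 | (R)-4-benzyl-3-{[4-(hydroxymethyl)-2,6-dimethoxyphenoxy]acetyl}-1,3-oxazolidin-2-one | COc1cc(CO)cc(OC)c1OCC(=O)N1[C@H](Cc2ccccc2)COC1=O | intermediate
7 | 5-iodovanillin | COc1cc(C=O)cc(I)c1O | starting material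
8 | aryl benzyl ether iodide | COc1cc(COc2c(I)cc(C=O)cc2OC)cc(OC)c1OCC(=O)N1[C@H](Cc2ccccc2)COC1=O | intermediate
9 | ethyl diazoacetate | CCOC(=O)C=[N+]=[N-] | starting material
10 | aryl diazoacetate | COc1cc(COc2c(cc(C=O)cc2OC)C(=[N+]=[N-])C(=O)OCC)cc(OC)c1OCC(=O)N1[C@H](Cc2ccccc2)COC1=O | intermediate
11 | ethyl (2R,3S)-cis-5-formyl-dihydrobenzofuran-3-carboxylate | COc1cc([C@@H]2Oc3c(OC)cc(C=O)cc3[C@@H]2C(=O)OCC)cc(OC)c1OCC(=O)N1[C@H](Cc2ccccc2)COC1=O | intermediate
12 | ethyl (2R,3S)-cis-5-(1,3-dioxolan-2-yl)-dihydrobenzofuran-3-carboxylate | COc1cc([C@@H]2Oc3c(OC)cc(C4OCCO4)cc3[C@@H]2C(=O)OCC)cc(OC)c1OCC(=O)N1[C@H](Cc2ccccc2)COC1=O | intermediate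
13 | ethyl (2R,3R)-trans-5-(1,3-dioxolan-2-yl)-dihydrobenzofuran-3-carboxylate | COc1cc([C@@H]2Oc3c(OC)cc(C4OCCO4)cc3[C@H]2C(=O)OCC)cc(OC)c1OCC(=O)N1[C@H](Cc2ccccc2)COC1=O | intermediate
14 | vanillin acetate | COc1cc(C=O)ccc1OC(C)=O | starting material
15 | O-TMS anti-aldol imide | COc1cc([C@H](O[Si](C)(C)C)[C@@H](C(=O)N2[C@H](Cc3ccccc3)COC2=O)Oc2c(OC)cc([C@@H]3Oc4c(OC)cc(C5OCCO5)cc4[C@H]3C(=O)OCC)cc2OC)ccc1OC(C)=O | intermediate
16 | reduced acetal silyl ether | COc1cc([C@H](O[Si](C)(C)C)[C@@H](CO)Oc2c(OC)cc([C@@H]3Oc4c(OC)cc(C5OCCO5)cc4[C@H]3CO)cc2OC)ccc1O | intermediate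
17 | (2R,3S)-2-{4-[(1S,2R)-1,3-dihydroxy-1-(4-hydroxy-3-methoxyphenyl)propan-2-yl]oxy-3,5-dimethoxyphenyl}-3-(hydroxymethyl)-7-methoxy-2,3-dihydrobenzofuran-5-carbaldehyde | COc1cc([C@H](O)[C@@H](CO)Oc2c(OC)cc([C@@H]3Oc4c(OC)cc(C=O)cc4[C@H]3CO)cc2OC)ccc1O | target

## Count and risks
Total steps: 8. Longest linear sequence: 7 (steps 1, 3, 4, 5, 6, 7, 8).

**Step 6** is at risk from the carbene meeting a free aldehyde, from the ee and cis selectivity on a crowded ether, and from the epimerisation. The fallback sets out from 10 and comes back at 12. It stops using the carbene step as the source of chirality.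
- Achiral Rh2(OAc)4 insertion and the same acetalisation give the stereorandom dihydrobenzofuran acetal F1.
- DDQ (dioxane, 80 °C) dehydrogenates it to the flat benzofuran-3-carboxylate F2.
- A chiral Ru–NHC catalyst under H2 (60 bar) adds hydrogen syn to one face of the furan C2=C3 bond and returns cis-ester 12.
- DBU then takes 12 to 13.

**Step 7** is at risk because the anti-aldol is untested on a glycolate-type imide. The fallback sets out from 13 and comes back at 17. It replaces auxiliary control by reagent control.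
- EtSLi (THF, 0 °C) displaces the auxiliary to give the S-ethyl thioester F3.
- Et3N/TMSOTf gives the (Z)-ketene silyl thioacetal F4.
- A Mukaiyama–Kobayashi aldol with 14 gives the anti-aldol thioester F5. Conditions are Sn(OTf)2, a chiral proline-derived diamine, Bu2Sn(OAc)2, CH2Cl2, −78 °C, which are known to give anti-α-alkoxy-β-hydroxy thioesters.
- LiBH4 gives the acetal polyol F6, and 1 M HCl releases 17.

**Step 5** is at risk because the iodide is ortho-hindered and the diazo product is sensitive. The fallback sets out from 8 and comes back at 10. It builds the C–C bond first and the diazo group afterwards.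
- Pd(dba)2/P(t-Bu)3/ZnF2 coupling of 8 with the trimethylsilyl ketene acetal of ethyl acetate gives the ethyl arylacetate F7.
- Regitz diazo transfer (p-ABSA, DBU, MeCN) gives 10.

## Further compounds
F1 | step 6 | stereorandom ethyl 5-(1,3-dioxolan-2-yl)-2-aryl-2,3-dihydrobenzofuran-3-carboxylate | COc1cc(C2Oc3c(OC)cc(C4OCCO4)cc3C2C(=O)OCC)cc(OC)c1OCC(=O)N1[C@H](Cc2ccccc2)COC1=O
F2 | step 6 | ethyl 5-(1,3-dioxolan-2-yl)-2-aryl-7-methoxybenzofuran-3-carboxylate | COc1cc(-c2oc3c(OC)cc(C4OCCO4)cc3c2C(=O)OCC)cc(OC)c1OCC(=O)N1[C@H](Cc2ccccc2)COC1=O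
F3 | step 7 | S-ethyl aryloxythioacetate of the trans-dihydrobenzofuran | COc1cc([C@@H]2Oc3c(OC)cc(C4OCCO4)cc3[C@H]2C(=O)OCC)cc(OC)c1OCC(=O)SCC
F4 | step 7 | (Z)-ketene silyl thioacetal | COc1cc([C@@H]2Oc3c(OC)cc(C4OCCO4)cc3[C@H]2C(=O)OCC)cc(OC)c1O/C=C(\SCC)O[Si](C)(C)C
F5 | step 7 | anti-aldol thioester | COc1cc([C@H](O)[C@@H](C(=O)SCC)Oc2c(OC)cc([C@@H]3Oc4c(OC)cc(C5OCCO5)cc4[C@H]3C(=O)OCC)cc2OC)ccc1OC(C)=O
F6 | step 7 | acetal polyol | COc1cc([C@H](O)[C@@H](CO)Oc2c(OC)cc([C@@H]3Oc4c(OC)cc(C5OCCO5)cc4[C@H]3CO)cc2OC)ccc1O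
F7 | step 5 | ethyl arylacetate | COc1cc(COc2c(CC(=O)OCC)cc(C=O)cc2OC)cc(OC)c1OCC(=O)N1[C@H](Cc2ccccc2)COC1=O
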